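**Plan**
Retrosynthetic cuts, in order: the O8–C1′ ester bond; the C12–O6 lactone bond together with the C11=C13 methylene; the C4=C5 alkene of the ten-membered ring; then C3–C4, C5–C6, C7–C8 and C1–C2 of the open chain.
Forward: C1–C2 (alkenylalanate plus oxirane), C7–C8 (auxiliary aldol), C5–C6 (alkoxymethyl addition to a Weinreb amide) and C3–C4 (phosphonoacetate alkylation) build the chain; the ten-membered carbocycle closes first, the γ-lactone second, and the C8 acyl chain is attached last.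
Enabling feature: across the ring bond C4=C5, C15 lies cis to C6 (ring bonds C3–C4 and C5–C6 trans); with C15 as an ester this is the Z-enoate, the kinetic product of a bis(2,2,2-trifluoroethyl) phosphonate.
Stereochemistry: C7 and C8 from an oxazolidinone-controlled syn-aldol, C6 from a hydroxyl-directed 1,3-syn ketone reduction, C3′ from (S)-glycidol; E-C1=C10 from syn-carboalumination, C4=C5 from the key olefination.

Key step: step 17

Remark: locants C1–C15 follow germacrane numbering (C11–C13 lactone carbons, C14 the methyl on C10, C15 on C4, primed locants for the C8 acyl chain); tert-butyl(but-3-yn-1-yloxy)dimethylsilane and tributyl(iodomethyl)stannane are taken as purchasable.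

Step 1
Reactants: 1 tert-butyl(but-3-yn-1-yloxy)dimethylsilane; 2 oxirane
Product: 5 (3E)-6-{[tert-butyl(dimethyl)silyl]oxy}-4-methylhex-3-en-1-ol, via vinylalane 3 (not isolated), via lithium alanate 4 (not isolated)
Conditions: AlMe3, Cp2ZrCl2 (cat.), CH2Cl2, 0 °C → rt; evaporate; n-BuLi, hexane/THF, −78 °C; then 2, −78 → 0 °C
Reagents that add atoms: trimethylaluminium, C[Al](C)C
Why: Zirconium-catalysed syn-carboalumination (Negishi) puts the methyl on the internal alkyne carbon and aluminium on the terminus, fixing the E geometry of C1=C10, and the derived alanate opens oxirane with retention to add C2–C3.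

Step 2
Reactants: 5 (3E)-6-{[tert-butyl(dimethyl)silyl]oxy}-4-methylhex-3-en-1-ol
Product: 6 tert-butyl{[(3E)-6-chloro-3-methylhex-3-en-1-yl]oxy}dimethylsilane
Conditions: PPh3, N-chlorosuccinimide, CH2Cl2, 0 °C → rt
Reagents that add atoms: N-chlorosuccinimide, O=C1CCC(=O)N1Cl
Why: Appel-type chlorination turns the primary alcohol into a chloride that should survive the organometallic, hydride and Lewis-acid steps ahead and is kept in reserve for C3–C4 bond formation.

Step 3
Reactants: 6 tert-butyl{[(3E)-6-chloro-3-methylhex-3-en-1-yl]oxy}dimethylsilane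
Product: 7 (3E)-6-chloro-3-methylhex-3-en-1-ol
Conditions: camphorsulfonic acid (cat.), MeOH, 0 °C → rt
Reagents that add atoms: none
Why: Acid-catalysed methanolysis removes the primary silyl ether without touching the alkyl chloride or the trisubstituted alkene.

Step 4
Reactants: 7 (3E)-6-chloro-3-methylhex-3-en-1-ol
Product: 8 (3E)-6-chloro-3-methylhex-3-enal
Conditions: Dess–Martin periodinane, NaHCO3, CH2Cl2, 0 °C
Reagents that add atoms: none
Why: Buffered Dess–Martin oxidation gives the β,γ-unsaturated aldehyde under non-basic conditions that should not move the alkene into conjugation; the crude aldehyde is used at once.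

Step 5
Reactants: 9 (4R)-4-benzyl-1,3-oxazolidin-2-one; 10 (2E)-but-2-enoyl chloride
Product: 11 (4R)-4-benzyl-3-[(2E)-but-2-enoyl]-1,3-oxazolidin-2-one
Conditions: n-BuLi, THF, −78 °C; then 10, −78 → 0 °C
Reagents that add atoms: none
Why: N-Acylation of the lithiated oxazolidinone with an acid chloride is the standard entry to Evans imides.

Step 6
Reactants: 12 tributyl(iodomethyl)stannane; 13 (4-methoxyphenyl)methanol
Product: 14 tributyl{[(4-methoxyphenyl)methoxy]methyl}stannane
Conditions: NaH, THF/DMF, 0 °C; then 12, rt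
Reagents that add atoms: none
Why: Williamson etherification of the sodium alkoxide with the iodomethylstannane gives the α-alkoxymethylstannane needed for tin–lithium exchange.

Step 7
Reactants: 11 (4R)-4-benzyl-3-[(2E)-but-2-enoyl]-1,3-oxazolidin-2-one; 8 (3E)-6-chloro-3-methylhex-3-enal
Product: 16 (4R)-4-benzyl-3-[(2R,3S,5E)-8-chloro-2-ethenyl-3-hydroxy-5-methyloct-5-enoyl]-1,3-oxazolidin-2-one, via boron dienolate 15 (not isolated)
Conditions: Bu2BOTf, Et3N, CH2Cl2, −78 → 0 °C; then 8, −78 → 0 °C; pH 7 buffer, MeOH, H2O2, 0 °C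
Reagents that add atoms: none
Why: Evans syn-aldol reaction of the Z-boron dienolate, which reacts at its α-carbon through a Zimmerman–Traxler chair; the (R)-benzyl auxiliary shields one enolate face, so C7 and C8 are set together and the vinyl group becomes the future C11–C12 unit.

Step 8
Reactants: 16 aldol imide
Product: 17 (2R,3S,5E)-8-chloro-2-ethenyl-3-hydroxy-N-methoxy-N,5-dimethyloct-5-enamide
Conditions: MeNH(OMe)·HCl, AlMe3, CH2Cl2, −20 → 0 °C
Reagents that add atoms: N,O-dimethylhydroxylamine hydrochloride, CNOC.Cl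
Why: Aluminium-amide transamidation, assisted by the free β-hydroxyl, releases the auxiliary and should give the Weinreb amide without epimerising C7.

Step 9
Reactants: 17 Weinreb amide; 14 tributyl{[(4-methoxyphenyl)methoxy]methyl}stannane
Product: 19 (3R,4S,6E)-9-chloro-3-ethenyl-4-hydroxy-1-[(4-methoxyphenyl)methoxy]-6-methylnon-6-en-2-one, via alkoxymethyllithium 18 (not isolated)
Conditions: 14, n-BuLi, THF, −78 °C; then 17, −78 °C; aq. NH4Cl
Reagents that add atoms: none
Why: Tin–lithium exchange gives the alkoxymethyllithium, which adds once to the Weinreb amide through the chelated tetrahedral adduct (one further equivalent is consumed by the hydroxyl) and delivers C5 as a PMB-protected hydroxymethyl ketone.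

Step 10
Reactants: 19 β-hydroxy ketone
Product: 20 (2S,3R,4S,6E)-9-chloro-3-ethenyl-1-[(4-methoxyphenyl)methoxy]-6-methylnon-6-ene-2,4-diol
Conditions: Et2BOMe, THF/MeOH (4:1), −78 °C; NaBH4; then MeOH azeotrope
Reagents that add atoms: none
Why: Narasaka–Prasad reduction: the β-hydroxy ketone is held as a six-membered diethylboron chelate and hydride attacks axially, on the face away from the axial vinyl group, so the new C6 carbinol is 1,3-syn to O8 and the all-syn C6–C7–C8 triad results.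

Step 11
Reactants: 20 syn-diol
Product: 21 (3R,4S,6E)-9-chloro-3-[(4S)-2-(4-methoxyphenyl)-1,3-dioxolan-4-yl]-6-methylnona-1,6-dien-4-ol (both acetal epimers)
Conditions: DDQ, 4 Å molecular sieves, CH2Cl2, 0 °C
Reagents that add atoms: none
Why: Anhydrous DDQ oxidation of the PMB ether gives an oxocarbenium ion that the adjacent C6 hydroxyl traps as a five-membered 4-methoxybenzylidene acetal (oxidative acetalisation), which tells O6 from O8 because O8 could only close a seven-membered ring.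

Step 12
Reactants: 21 hydroxy acetal
Product: 22 {[(3S,4S,6E)-9-chloro-3-[(4S)-2-(4-methoxyphenyl)-1,3-dioxolan-4-yl]-6-methylnona-1,6-dien-4-yl]oxy}triethylsilane
Conditions: Et3SiOTf, 2,6-lutidine, CH2Cl2, −78 °C
Reagents that add atoms: triethylsilyl trifluoromethanesulfonate, CC[Si](CC)(CC)OS(=O)(=O)C(F)(F)F
Why: Silyl triflate/2,6-lutidine silylation of the one remaining (C8) hydroxyl at low temperature leaves the acid-labile acetal intact.

Step 13
Reactants: 22 silyl acetal
Product: 23 (2S,3S,4S,6E)-9-chloro-3-ethenyl-2-[(4-methoxyphenyl)methoxy]-6-methyl-4-[(triethylsilyl)oxy]non-6-en-1-ol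
Conditions: iBu2AlH, CH2Cl2, −78 → 0 °C
Reagents that add atoms: none
Why: Regioselective reductive opening of the benzylidene acetal: aluminium binds the less hindered primary oxygen, so hydride delivery leaves the PMB ether on the secondary O6 and frees the C5 primary alcohol.

Step 14
Reactants: 23 chloro alcohol
Product: 24 (2S,3S,4S,6E)-3-ethenyl-9-iodo-2-[(4-methoxyphenyl)methoxy]-6-methyl-4-[(triethylsilyl)oxy]non-6-en-1-ol
Conditions: NaI, NaHCO3, 2-butanone, 80 °C
Reagents that add atoms: sodium iodide, [Na+].[I-]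
Why: Finkelstein halide exchange converts the dormant primary chloride into the iodide needed for alkylation of a soft carbanion.

Step 15
Reactants: 24 iodo alcohol; 25 methyl [bis(2,2,2-trifluoroethoxy)phosphoryl]acetate
Product: 26 methyl (5E,8S,9S,10S)-2-[bis(2,2,2-trifluoroethoxy)phosphoryl]-9-ethenyl-11-hydroxy-10-[(4-methoxyphenyl)methoxy]-6-methyl-8-[(triethylsilyl)oxy]undec-5-enoate (both C2 epimers)
Conditions: 25 (3 equiv), NaH (2.8 equiv), DMF, 0 °C; then 24, rt → 40 °C
Reagents that add atoms: none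
Why: SN2 alkylation of the sodium phosphonoacetate by the primary iodide forms C3–C4; the stabilised carbanion, kept in excess over NaH, is too weak a base to ionise the free C5 hydroxyl, and either C4 epimer serves.

Step 16
Reactants: 26 hydroxy phosphonate
Product: 27 methyl (5E,8S,9S,10S)-2-[bis(2,2,2-trifluoroethoxy)phosphoryl]-9-ethenyl-10-[(4-methoxyphenyl)methoxy]-6-methyl-11-oxo-8-[(triethylsilyl)oxy]undec-5-enoate (both C2 epimers)
Conditions: Dess–Martin periodinane, NaHCO3, CH2Cl2, 0 °C → rt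
Reagents that add atoms: none
Why: Buffered Dess–Martin oxidation converts the primary alcohol into the α-alkoxy aldehyde under non-epimerising conditions; the aldehyde is taken directly into the ring closure.

Step 17
Reactants: 27 seco phosphonate aldehyde
Product: 28 methyl (1Z,3R,4S,5S,7E)-4-ethenyl-3-[(4-methoxyphenyl)methoxy]-7-methyl-5-[(triethylsilyl)oxy]cyclodeca-1,7-diene-1-carboxylate
Conditions: KN(SiMe3)2, 18-crown-6, THF, about 1 mM, −78 → −30 °C (27 added by syringe pump)
Reagents that add atoms: none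
Why: KN(SiMe3)2 with 18-crown-6 removes the C4 proton (both C4 epimers of 27 give the same potassium carbanion), which adds to the C5 aldehyde and, through the oxaphosphetane, eliminates potassium bis(trifluoroethyl) phosphate to form C4=C5. The closest known reaction type is the Still–Gennari variant of the Horner–Wadsworth–Emmons olefination in its intramolecular, high-dilution macrocyclisation form. The one ring that closes, the ten-membered carbocycle, does so by addition of the C4 carbanion to the exocyclic C5 carbonyl (10-exo-trig) followed by elimination. No stereocentre is created; the step must deliver the Z-enoate (C15 ester cis to C6, the ring-trans alkene), keep C6 intact and favour monomer over oligomer. The electron-poor trifluoroethoxy groups and the crown-separated potassium ion should make collapse of the first adduct faster than its reversal, so the kinetic Z geometry is kept, while low temperature without excess base protects the α-alkoxy aldehyde and slow addition at high dilution suppresses intermolecular olefination. The E-C1=C10 alkene and the compact vinyl group at C7 shorten the freely rotating segment between the reacting carbons.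

Step 18
Reactants: 28 macrocyclic Z-enoate
Product: 29 [(1Z,3R,4S,5S,7E)-4-ethenyl-3-[(4-methoxyphenyl)methoxy]-7-methyl-5-[(triethylsilyl)oxy]cyclodeca-1,7-dien-1-yl]methanol
Conditions: iBu2AlH, CH2Cl2, −78 °C
Reagents that add atoms: none
Why: 1,2-Reduction of the conjugated ester by iBu2AlH at low temperature gives the C15 allylic alcohol without affecting alkene geometry, the ethers or the vinyl group.

Step 19
Reactants: 29 allylic alcohol
Product: 30 tert-butyl{[(1Z,3R,4S,5S,7E)-4-ethenyl-3-[(4-methoxyphenyl)methoxy]-7-methyl-5-[(triethylsilyl)oxy]cyclodeca-1,7-dien-1-yl]methoxy}dimethylsilane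
Conditions: tBuMe2SiCl, imidazole, DMF, 0 °C
Reagents that add atoms: tert-butyldimethylsilyl chloride, CC(C)(C)[Si](C)(C)Cl
Why: Standard silylation of the primary allylic alcohol; the TBS group is chosen to outlast the later selective removal of the secondary triethylsilyl ether.

Step 20
Reactants: 30 vinyl macrocycle
Product: 32 2-[(1S,2R,3Z,7E,10S)-4-({[tert-butyl(dimethyl)silyl]oxy}methyl)-2-[(4-methoxyphenyl)methoxy]-8-methyl-10-[(triethylsilyl)oxy]cyclodeca-3,7-dien-1-yl]ethan-1-ol, via alkylborane 31 (not isolated)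
Conditions: 9-BBN, THF, 0 °C → rt; then aq. NaOH, H2O2, 0 °C
Reagents that add atoms: hydrogen peroxide, OO
Why: Anti-Markovnikov hydroboration–oxidation with bulky 9-BBN, which strongly prefers the monosubstituted vinyl group over the two trisubstituted ring alkenes, installs the C12 hydroxyl.

Step 21
Reactants: 32 C12 alcohol
Product: 33 (1R,2Z,6E,9S,10S)-3-({[tert-butyl(dimethyl)silyl]oxy}methyl)-10-(2-hydroxyethyl)-7-methyl-9-[(triethylsilyl)oxy]cyclodeca-2,6-dien-1-ol
Conditions: DDQ, CH2Cl2/pH 7 phosphate buffer, 0 °C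
Reagents that add atoms: none
Why: Oxidative PMB cleavage with DDQ in wet, buffered dichloromethane frees the allylic C6 hydroxyl while silyl ethers and alkenes stay untouched.

Step 22
Reactants: 33 1,4-diol
Product: 35 (3aS,4S,6E,10Z,11aR)-10-({[tert-butyl(dimethyl)silyl]oxy}methyl)-6-methyl-4-[(triethylsilyl)oxy]-3a,4,5,8,9,11a-hexahydrocyclodeca[b]furan-2(3H)-one, via lactol 34 (not isolated)
Conditions: TEMPO (cat.), PhI(OAc)2, CH2Cl2, rt
Reagents that add atoms: none
Why: Nitroxyl-catalysed oxidative lactonisation: the primary C12 alcohol is oxidised selectively to the aldehyde, which closes onto O6 as the lactol and is oxidised again to the trans-fused γ-lactone; O8 is silylated, so only the 6,12-lactone can form.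

Step 23
Reactants: 35 γ-lactone
Product: 38 (3aS,4S,6E,10Z,11aR)-10-({[tert-butyl(dimethyl)silyl]oxy}methyl)-6-methyl-3-methylidene-4-[(triethylsilyl)oxy]-3a,4,5,8,9,11a-hexahydrocyclodeca[b]furan-2(3H)-one, via Mannich base 36 (not isolated), via methiodide 37 (not isolated)
Conditions: LiN(iPr)2, THF, −78 °C; Me2N=CH2 I, −78 °C → rt; then MeI, MeOH, rt; then aq. NaHCO3, CH2Cl2
Reagents that add atoms: N,N-dimethylmethyleneiminium iodide (Eschenmoser's salt), C=[N+](C)C.[I-]
Why: Lactone-enolate Mannich reaction with Eschenmoser's salt, then quaternisation and Hofmann-type elimination, is the standard α-methylenation sequence and introduces C13; the enolate forms at C11, so C7 is not at risk.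

Step 24
Reactants: 38 bis-silyl α-methylene lactone
Product: 39 (3aR,4S,6E,10Z,11aR)-10-({[tert-butyl(dimethyl)silyl]oxy}methyl)-4-hydroxy-6-methyl-3-methylidene-3a,4,5,8,9,11a-hexahydrocyclodeca[b]furan-2(3H)-one
Conditions: pyridinium p-toluenesulfonate (cat.), MeOH/CH2Cl2, 0 °C
Reagents that add atoms: none
Why: A secondary triethylsilyl ether is methanolysed under mild acid catalysis much faster than a primary TBS ether, so only the C8 hydroxyl should be freed.

Step 25
Reactants: 40 (S)-glycidol; 41 vinylmagnesium bromide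
Product: 42 (2R)-pent-4-ene-1,2-diol
Conditions: CuI (cat.), THF, −40 → 0 °C
Reagents that add atoms: none
Why: Copper-catalysed Grignard opening of the epoxide at its terminal carbon leaves the stereocentre untouched, so (S)-glycidol gives the (R)-diol that becomes C3′.

Step 26
Reactants: 42 (2R)-pent-4-ene-1,2-diol
Product: 43 (2R)-2-hydroxypent-4-en-1-yl acetate
Conditions: AcCl, 2,4,6-collidine, CH2Cl2, −78 °C
Reagents that add atoms: acetyl chloride, CC(Cl)=O
Why: Low-temperature acylation with acetyl chloride and collidine is selective for the primary hydroxyl of a 1,2-diol.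

Step 27
Reactants: 43 (2R)-2-hydroxypent-4-en-1-yl acetate
Product: 44 (2R)-2-[(triethylsilyl)oxy]pent-4-en-1-yl acetate
Conditions: Et3SiCl, imidazole, CH2Cl2, 0 °C
Reagents that add atoms: chlorotriethylsilane, CC[Si](Cl)(CC)CC
Why: Imidazole-mediated silylation of the secondary alcohol; the triethylsilyl group is chosen for mild removal in the last step.

Step 28
Reactants: 44 (2R)-2-[(triethylsilyl)oxy]pent-4-en-1-yl acetate
Product: 46 (2R)-4-oxo-2-[(triethylsilyl)oxy]butyl acetate, via ozonide 45 (not isolated)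
Conditions: O3, CH2Cl2, −78 °C; then PPh3, −78 °C → rt
Reagents that add atoms: ozone, [O-][O+]=O
Why: Ozonolysis with reductive work-up cleaves the terminal alkene to the aldehyde (C1′) without affecting the ester or the silyl ether.

Step 29
Reactants: 46 (2R)-4-oxo-2-[(triethylsilyl)oxy]butyl acetate
Product: 48 (2R)-3-formyl-2-[(triethylsilyl)oxy]but-3-en-1-yl acetate, via Mannich base 47 (not isolated)
Conditions: Me2N=CH2 I, Et3N, CH2Cl2, rt
Reagents that add atoms: N,N-dimethylmethyleneiminium iodide (Eschenmoser's salt), C=[N+](C)C.[I-]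
Why: Mannich condensation with Eschenmoser's salt and β-elimination of dimethylamine is the standard α-methylenation of aldehydes; once methylenated, the product has no α-hydrogen and can no longer lose the β-silyloxy group.

Step 30
Reactants: 48 (2R)-3-formyl-2-[(triethylsilyl)oxy]but-3-en-1-yl acetate
Product: 49 (3R)-4-(acetyloxy)-2-methylidene-3-[(triethylsilyl)oxy]butanoic acid
Conditions: NaClO2, NaH2PO4, 2-methylbut-2-ene, tBuOH/H2O, 0 °C → rt
Reagents that add atoms: sodium chlorite, [Na+].[O-]Cl=O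
Why: Pinnick oxidation converts the enal into the acrylic acid under mildly acidic, chlorine-scavenged conditions compatible with the acetate, the silyl ether and the 1,1-disubstituted alkene.

Step 31
Reactants: 39 C8 alcohol; 49 (3R)-4-(acetyloxy)-2-methylidene-3-[(triethylsilyl)oxy]butanoic acid
Product: 51 (3aR,4S,6E,10Z,11aR)-10-({[tert-butyl(dimethyl)silyl]oxy}methyl)-6-methyl-3-methylidene-2-oxo-2,3,3a,4,5,8,9,11a-octahydrocyclodeca[b]furan-4-yl (3R)-4-(acetyloxy)-2-methylidene-3-[(triethylsilyl)oxy]butanoate, via mixed anhydride 50 (not isolated)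
Conditions: 49, 2,4,6-trichlorobenzoyl chloride, Et3N, toluene, rt; then 39, DMAP, toluene, rt
Reagents that add atoms: none
Why: Yamaguchi esterification: the mixed anhydride passes the acyl group through the acylpyridinium to the hindered secondary C8 alcohol under conditions that tolerate both α-methylene carbonyl units.

Step 32
Reactants: 51 bis-silyl ester
Product: 52 (3aR,4S,6E,10Z,11aR)-10-(hydroxymethyl)-6-methyl-3-methylidene-2-oxo-2,3,3a,4,5,8,9,11a-octahydrocyclodeca[b]furan-4-yl (3R)-4-(acetyloxy)-3-hydroxy-2-methylidenebutanoate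
Conditions: HF·pyridine, pyridine, THF, 0 °C → rt
Reagents that add atoms: none
Why: Buffered HF·pyridine cleaves both silyl ethers under mildly acidic conditions that should avoid 4′→3′ acetyl migration, conjugate addition to the methylene lactone and transannular cyclisation of the 1(10),4-diene.

**Compound list**
1 | tert-butyl(but-3-yn-1-yloxy)dimethylsilane | C#CCCO[Si](C)(C)C(C)(C)C | starting material
2 | oxirane | C1CO1 | starting material
3 | [(1E)-4-{[tert-butyl(dimethyl)silyl]oxy}-2-methylbut-1-en-1-yl]dimethylalane | C[Al](C)/C=C(\C)CCO[Si](C)(C)C(C)(C)C | intermediate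
4 | lithium butyl[(1E)-4-{[tert-butyl(dimethyl)silyl]oxy}-2-methylbut-1-en-1-yl]dimethylalanate | [Li+].CCCC[Al-](C)(C)/C=C(\C)CCO[Si](C)(C)C(C)(C)C | intermediate
5 | (3E)-6-{[tert-butyl(dimethyl)silyl]oxy}-4-methylhex-3-en-1-ol | OCC/C=C(\C)CCO[Si](C)(C)C(C)(C)C | intermediate
6 | tert-butyl{[(3E)-6-chloro-3-methylhex-3-en-1-yl]oxy}dimethylsilane | ClCC/C=C(\C)CCO[Si](C)(C)C(C)(C)C | intermediate
7 | (3E)-6-chloro-3-methylhex-3-en-1-ol | ClCC/C=C(\C)CCO | intermediate
8 | (3E)-6-chloro-3-methylhex-3-enal | ClCC/C=C(\C)CC=O | intermediate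
9 | (4R)-4-benzyl-1,3-oxazolidin-2-one | O=C1N[C@H](Cc2ccccc2)CO1 | starting material
10 | (2E)-but-2-enoyl chloride | C/C=C/C(Cl)=O | starting material
11 | (4R)-4-benzyl-3-[(2E)-but-2-enoyl]-1,3-oxazolidin-2-one | C/C=C/C(=O)N1C(=O)OC[C@H]1Cc1ccccc1 | intermediate
12 | tributyl(iodomethyl)stannane | CCCC[Sn](CCCC)(CCCC)CI | starting material
13 | (4-methoxyphenyl)methanol | COc1ccc(CO)cc1 | starting material
14 | tributyl{[(4-methoxyphenyl)methoxy]methyl}stannane | CCCC[Sn](CCCC)(CCCC)COCc1ccc(OC)cc1 | intermediate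
15 | dibutylboron (Z)-dienolate of 11 | C=C/C=C(\OB(CCCC)CCCC)N1C(=O)OC[C@H]1Cc1ccccc1 | intermediate
16 | (4R)-4-benzyl-3-[(2R,3S,5E)-8-chloro-2-ethenyl-3-hydroxy-5-methyloct-5-enoyl]-1,3-oxazolidin-2-one | ClCC/C=C(\C)C[C@H](O)[C@@H](C=C)C(=O)N1C(=O)OC[C@H]1Cc1ccccc1 | intermediate
17 | (2R,3S,5E)-8-chloro-2-ethenyl-3-hydroxy-N-methoxy-N,5-dimethyloct-5-enamide | ClCC/C=C(\C)C[C@H](O)[C@@H](C=C)C(=O)N(C)OC | intermediate
18 | {[(4-methoxyphenyl)methoxy]methyl}lithium | [Li]COCc1ccc(OC)cc1 | intermediate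
19 | (3R,4S,6E)-9-chloro-3-ethenyl-4-hydroxy-1-[(4-methoxyphenyl)methoxy]-6-methylnon-6-en-2-one | ClCC/C=C(\C)C[C@H](O)[C@@H](C=C)C(=O)COCc1ccc(OC)cc1 | intermediate
20 | (2S,3R,4S,6E)-9-chloro-3-ethenyl-1-[(4-methoxyphenyl)methoxy]-6-methylnon-6-ene-2,4-diol | ClCC/C=C(\C)C[C@H](O)[C@@H](C=C)[C@H](O)COCc1ccc(OC)cc1 | intermediate
21 | (3R,4S,6E)-9-chloro-3-[(4S)-2-(4-methoxyphenyl)-1,3-dioxolan-4-yl]-6-methylnona-1,6-dien-4-ol (both acetal epimers) | ClCC/C=C(\C)C[C@H](O)[C@@H](C=C)[C@H]1COC(c2ccc(OC)cc2)O1 | intermediate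
22 | {[(3S,4S,6E)-9-chloro-3-[(4S)-2-(4-methoxyphenyl)-1,3-dioxolan-4-yl]-6-methylnona-1,6-dien-4-yl]oxy}triethylsilane | ClCC/C=C(\C)C[C@H](O[Si](CC)(CC)CC)[C@@H](C=C)[C@H]1COC(c2ccc(OC)cc2)O1 | intermediate
23 | (2S,3S,4S,6E)-9-chloro-3-ethenyl-2-[(4-methoxyphenyl)methoxy]-6-methyl-4-[(triethylsilyl)oxy]non-6-en-1-ol | ClCC/C=C(\C)C[C@H](O[Si](CC)(CC)CC)[C@@H](C=C)[C@H](OCc1ccc(OC)cc1)CO | intermediate
24 | (2S,3S,4S,6E)-3-ethenyl-9-iodo-2-[(4-methoxyphenyl)methoxy]-6-methyl-4-[(triethylsilyl)oxy]non-6-en-1-ol | ICC/C=C(\C)C[C@H](O[Si](CC)(CC)CC)[C@@H](C=C)[C@H](OCc1ccc(OC)cc1)CO | intermediate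
25 | methyl [bis(2,2,2-trifluoroethoxy)phosphoryl]acetate | COC(=O)CP(=O)(OCC(F)(F)F)OCC(F)(F)F | starting material
26 | methyl (5E,8S,9S,10S)-2-[bis(2,2,2-trifluoroethoxy)phosphoryl]-9-ethenyl-11-hydroxy-10-[(4-methoxyphenyl)methoxy]-6-methyl-8-[(triethylsilyl)oxy]undec-5-enoate (both C2 epimers) | COC(=O)C(CC/C=C(\C)C[C@H](O[Si](CC)(CC)CC)[C@@H](C=C)[C@H](OCc1ccc(OC)cc1)CO)P(=O)(OCC(F)(F)F)OCC(F)(F)F | intermediate
27 | methyl (5E,8S,9S,10S)-2-[bis(2,2,2-trifluoroethoxy)phosphoryl]-9-ethenyl-10-[(4-methoxyphenyl)methoxy]-6-methyl-11-oxo-8-[(triethylsilyl)oxy]undec-5-enoate (both C2 epimers) | COC(=O)C(CC/C=C(\C)C[C@H](O[Si](CC)(CC)CC)[C@@H](C=C)[C@H](OCc1ccc(OC)cc1)C=O)P(=O)(OCC(F)(F)F)OCC(F)(F)F | intermediate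
28 | methyl (1Z,3R,4S,5S,7E)-4-ethenyl-3-[(4-methoxyphenyl)methoxy]-7-methyl-5-[(triethylsilyl)oxy]cyclodeca-1,7-diene-1-carboxylate | COC(=O)/C1=C\[C@@H](OCc2ccc(OC)cc2)[C@H](C=C)[C@@H](O[Si](CC)(CC)CC)C/C(C)=C/CC1 | intermediate
29 | [(1Z,3R,4S,5S,7E)-4-ethenyl-3-[(4-methoxyphenyl)methoxy]-7-methyl-5-[(triethylsilyl)oxy]cyclodeca-1,7-dien-1-yl]methanol | OC/C1=C\[C@@H](OCc2ccc(OC)cc2)[C@H](C=C)[C@@H](O[Si](CC)(CC)CC)C/C(C)=C/CC1 | intermediate
30 | tert-butyl{[(1Z,3R,4S,5S,7E)-4-ethenyl-3-[(4-methoxyphenyl)methoxy]-7-methyl-5-[(triethylsilyl)oxy]cyclodeca-1,7-dien-1-yl]methoxy}dimethylsilane | CC(C)(C)[Si](C)(C)OC/C1=C\[C@@H](OCc2ccc(OC)cc2)[C@H](C=C)[C@@H](O[Si](CC)(CC)CC)C/C(C)=C/CC1 | intermediate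
31 | 9-{2-[(1S,2R,3Z,7E,10S)-4-({[tert-butyl(dimethyl)silyl]oxy}methyl)-2-[(4-methoxyphenyl)methoxy]-8-methyl-10-[(triethylsilyl)oxy]cyclodeca-3,7-dien-1-yl]ethyl}-9-borabicyclo[3.3.1]nonane | CC(C)(C)[Si](C)(C)OC/C1=C\[C@@H](OCc2ccc(OC)cc2)[C@H](CCB2C3CCCC2CCC3)[C@@H](O[Si](CC)(CC)CC)C/C(C)=C/CC1 | intermediate
32 | 2-[(1S,2R,3Z,7E,10S)-4-({[tert-butyl(dimethyl)silyl]oxy}methyl)-2-[(4-methoxyphenyl)methoxy]-8-methyl-10-[(triethylsilyl)oxy]cyclodeca-3,7-dien-1-yl]ethan-1-ol | CC(C)(C)[Si](C)(C)OC/C1=C\[C@@H](OCc2ccc(OC)cc2)[C@H](CCO)[C@@H](O[Si](CC)(CC)CC)C/C(C)=C/CC1 | intermediate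
33 | (1R,2Z,6E,9S,10S)-3-({[tert-butyl(dimethyl)silyl]oxy}methyl)-10-(2-hydroxyethyl)-7-methyl-9-[(triethylsilyl)oxy]cyclodeca-2,6-dien-1-ol | CC(C)(C)[Si](C)(C)OC/C1=C\[C@@H](O)[C@H](CCO)[C@@H](O[Si](CC)(CC)CC)C/C(C)=C/CC1 | intermediate
34 | (3aS,4S,6E,10Z,11aR)-10-({[tert-butyl(dimethyl)silyl]oxy}methyl)-6-methyl-4-[(triethylsilyl)oxy]-2,3,3a,4,5,8,9,11a-octahydrocyclodeca[b]furan-2-ol (both anomers) | C1C(O)O[C@@H]2/C=C(\CO[Si](C)(C)C(C)(C)C)CC/C=C(\C)C[C@H](O[Si](CC)(CC)CC)[C@@H]12 | intermediate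
35 | (3aS,4S,6E,10Z,11aR)-10-({[tert-butyl(dimethyl)silyl]oxy}methyl)-6-methyl-4-[(triethylsilyl)oxy]-3a,4,5,8,9,11a-hexahydrocyclodeca[b]furan-2(3H)-one | C1C(=O)O[C@@H]2/C=C(\CO[Si](C)(C)C(C)(C)C)CC/C=C(\C)C[C@H](O[Si](CC)(CC)CC)[C@@H]12 | intermediate
36 | (3aS,4S,6E,10Z,11aR)-10-({[tert-butyl(dimethyl)silyl]oxy}methyl)-3-[(dimethylamino)methyl]-6-methyl-4-[(triethylsilyl)oxy]-3a,4,5,8,9,11a-hexahydrocyclodeca[b]furan-2(3H)-one (C3 epimers) | CN(C)CC1C(=O)O[C@@H]2/C=C(\CO[Si](C)(C)C(C)(C)C)CC/C=C(\C)C[C@H](O[Si](CC)(CC)CC)[C@@H]12 | intermediate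
37 | trimethylammonium iodide of 36 (N-methyl quaternary salt; C3 epimers) | C[N+](C)(C)CC1C(=O)O[C@@H]2/C=C(\CO[Si](C)(C)C(C)(C)C)CC/C=C(\C)C[C@H](O[Si](CC)(CC)CC)[C@@H]12.[I-] | intermediate
38 | (3aS,4S,6E,10Z,11aR)-10-({[tert-butyl(dimethyl)silyl]oxy}methyl)-6-methyl-3-methylidene-4-[(triethylsilyl)oxy]-3a,4,5,8,9,11a-hexahydrocyclodeca[b]furan-2(3H)-one | C=C1C(=O)O[C@@H]2/C=C(\CO[Si](C)(C)C(C)(C)C)CC/C=C(\C)C[C@H](O[Si](CC)(CC)CC)[C@@H]12 | intermediate
39 | (3aR,4S,6E,10Z,11aR)-10-({[tert-butyl(dimethyl)silyl]oxy}methyl)-4-hydroxy-6-methyl-3-methylidene-3a,4,5,8,9,11a-hexahydrocyclodeca[b]furan-2(3H)-one | C=C1C(=O)O[C@@H]2/C=C(\CO[Si](C)(C)C(C)(C)C)CC/C=C(\C)C[C@H](O)[C@@H]12 | intermediate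
40 | (S)-glycidol, [(2S)-oxiran-2-yl]methanol | OC[C@H]1CO1 | starting material
41 | vinylmagnesium bromide | C=C[Mg]Br | starting material
42 | (2R)-pent-4-ene-1,2-diol | OC[C@H](O)CC=C | intermediate
43 | (2R)-2-hydroxypent-4-en-1-yl acetate | CC(=O)OC[C@H](O)CC=C | intermediate
44 | (2R)-2-[(triethylsilyl)oxy]pent-4-en-1-yl acetate | CC(=O)OC[C@H](O[Si](CC)(CC)CC)CC=C | intermediate
45 | (2R)-3-(1,2,4-trioxolan-3-yl)-2-[(triethylsilyl)oxy]propyl acetate (ozonide) | CC(=O)OC[C@H](O[Si](CC)(CC)CC)CC1OCOO1 | intermediate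
46 | (2R)-4-oxo-2-[(triethylsilyl)oxy]butyl acetate | CC(=O)OC[C@H](O[Si](CC)(CC)CC)CC=O | intermediate
47 | (2R)-3-[(dimethylamino)methyl]-4-oxo-2-[(triethylsilyl)oxy]butyl acetate (C3 epimers) | CC(=O)OC[C@H](O[Si](CC)(CC)CC)C(CN(C)C)C=O | intermediate
48 | (2R)-3-formyl-2-[(triethylsilyl)oxy]but-3-en-1-yl acetate | CC(=O)OC[C@H](O[Si](CC)(CC)CC)C(=C)C=O | intermediate
49 | (3R)-4-(acetyloxy)-2-methylidene-3-[(triethylsilyl)oxy]butanoic acid | CC(=O)OC[C@H](O[Si](CC)(CC)CC)C(=C)C(=O)O | intermediate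
50 | (3R)-4-(acetyloxy)-2-methylidene-3-[(triethylsilyl)oxy]butanoic 2,4,6-trichlorobenzoic anhydride | CC(=O)OC[C@H](O[Si](CC)(CC)CC)C(=C)C(=O)OC(=O)c1c(Cl)cc(Cl)cc1Cl | intermediate
51 | (3aR,4S,6E,10Z,11aR)-10-({[tert-butyl(dimethyl)silyl]oxy}methyl)-6-methyl-3-methylidene-2-oxo-2,3,3a,4,5,8,9,11a-octahydrocyclodeca[b]furan-4-yl (3R)-4-(acetyloxy)-2-methylidene-3-[(triethylsilyl)oxy]butanoate | C=C1C(=O)O[C@@H]2/C=C(\CO[Si](C)(C)C(C)(C)C)CC/C=C(\C)C[C@H](OC(=O)C(=C)[C@@H](O[Si](CC)(CC)CC)COC(C)=O)[C@@H]12 | intermediate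
52 | (3aR,4S,6E,10Z,11aR)-10-(hydroxymethyl)-6-methyl-3-methylidene-2-oxo-2,3,3a,4,5,8,9,11a-octahydrocyclodeca[b]furan-4-yl (3R)-4-(acetyloxy)-3-hydroxy-2-methylidenebutanoate | C=C1C(=O)O[C@@H]2/C=C(\CO)CC/C=C(\C)C[C@H](OC(=O)C(=C)[C@@H](O)COC(C)=O)[C@@H]12 | target

**Totals**
Total step count: 32. Longest linear sequence: 24 steps (steps 1–4, 7–24, 31 and 32).

**Steps most likely to fail**

Step 17. Intermolecular olefination may outrun closure of the strained ten-membered ring, and the α-alkoxy aldehyde may lose its C6 configuration to base before it olefinates. The fallback keeps the C4=C5 disconnection but changes the activating group to a diaryl phosphonate, which also gives Z-enoates and can be run under milder, sodium-templated conditions. It sets out from 24: alkylation with the sodium salt of ethyl [bis(2-methylphenoxy)phosphoryl]acetate should give the hydroxy diaryl phosphonate F1, Dess–Martin oxidation the aldehyde F2, and ring closure with NaI and DBU in THF at high dilution at 0 °C the ethyl ester macrocycle F3. Reduction of F3 with iBu2AlH returns the route at 29.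

Step 15. The weakly nucleophilic trifluoroethyl phosphonoacetate anion may substitute slowly, alkylate twice, or exchange a trifluoroethoxy group with the free C5 hydroxyl. The fallback masks that hydroxyl and unmasks it oxidatively. It sets out from 24: silylation with Et3SiCl and imidazole should give the bis(triethylsilyl) iodide F4, and alkylation with the sodium salt of 25 the bis-silyl phosphonate F5. A Swern oxidation ((COCl)2, DMSO, then Et3N), which cleaves and oxidises a primary triethylsilyl ether directly while leaving the secondary one, returns the route at 27.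

Step 24. The primary allylic TBS ether may be lost alongside the triethylsilyl ether, and the freed C8 hydroxyl may relactonise onto C12 under prolonged acid. The fallback replaces selective deprotection by global deprotection and selective reprotection. It sets out from 38: HF·pyridine in pyridine/THF should give the 8,15-diol F6, and silylation of the primary allylic hydroxyl alone (tBuMe2SiCl, imidazole, −20 °C) returns the route at 39.

**Further compounds**
F1 | step 17 | ethyl (5E,8S,9S,10S)-2-[bis(2-methylphenoxy)phosphoryl]-9-ethenyl-11-hydroxy-10-[(4-methoxyphenyl)methoxy]-6-methyl-8-[(triethylsilyl)oxy]undec-5-enoate (both C2 epimers) | CCOC(=O)C(CC/C=C(\C)C[C@H](O[Si](CC)(CC)CC)[C@@H](C=C)[C@H](OCc1ccc(OC)cc1)CO)P(=O)(Oc1ccccc1C)Oc1ccccc1C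
F2 | step 17 | ethyl (5E,8S,9S,10S)-2-[bis(2-methylphenoxy)phosphoryl]-9-ethenyl-10-[(4-methoxyphenyl)methoxy]-6-methyl-11-oxo-8-[(triethylsilyl)oxy]undec-5-enoate (both C2 epimers) | CCOC(=O)C(CC/C=C(\C)C[C@H](O[Si](CC)(CC)CC)[C@@H](C=C)[C@H](OCc1ccc(OC)cc1)C=O)P(=O)(Oc1ccccc1C)Oc1ccccc1C
F3 | step 17 | ethyl (1Z,3R,4S,5S,7E)-4-ethenyl-3-[(4-methoxyphenyl)methoxy]-7-methyl-5-[(triethylsilyl)oxy]cyclodeca-1,7-diene-1-carboxylate | CCOC(=O)/C1=C\[C@@H](OCc2ccc(OC)cc2)[C@H](C=C)[C@@H](O[Si](CC)(CC)CC)C/C(C)=C/CC1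
F4 | step 15 | triethyl{[(2S,3S,4S,6E)-3-ethenyl-9-iodo-2-[(4-methoxyphenyl)methoxy]-6-methyl-4-[(triethylsilyl)oxy]non-6-en-1-yl]oxy}silane | ICC/C=C(\C)C[C@H](O[Si](CC)(CC)CC)[C@@H](C=C)[C@H](OCc1ccc(OC)cc1)CO[Si](CC)(CC)CC
F5 | step 15 | methyl (5E,8S,9S,10S)-2-[bis(2,2,2-trifluoroethoxy)phosphoryl]-9-ethenyl-10-[(4-methoxyphenyl)methoxy]-6-methyl-8,11-bis[(triethylsilyl)oxy]undec-5-enoate (both C2 epimers) | COC(=O)C(CC/C=C(\C)C[C@H](O[Si](CC)(CC)CC)[C@@H](C=C)[C@H](OCc1ccc(OC)cc1)CO[Si](CC)(CC)CC)P(=O)(OCC(F)(F)F)OCC(F)(F)F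
F6 | step 24 | (3aR,4S,6E,10Z,11aR)-4-hydroxy-10-(hydroxymethyl)-6-methyl-3-methylidene-3a,4,5,8,9,11a-hexahydrocyclodeca[b]furan-2(3H)-one | C=C1C(=O)O[C@@H]2/C=C(\CO)CC/C=C(\C)C[C@H](O)[C@@H]12
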